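The time allowed this flask, 15 d, is 5.00 times the 3.00 d it has been followed so far, so I count how many half-lives fit into what remains.

common to all: substrate 1.7 M; gas 200 mM (held)
- eta: the very flask that is asked about, followed so far
- flask: time 15 d

eta run (percent of the substrate charged)

| time / d | substrate / % | triple product / % |
|---|---|---|
| 0.833 | 11 | 33 |
| 1.67 | 0 | 85 |
| 2.50 | 2 | 98 |
| 3.00 | 0 | 101 |

(readings scatter by 1.5 percentage points)

- the numbers in the tables scatter with a standard deviation of 1.5 percentage points
- at the start none of the gas is in solution
- the reaction counts as stopped when no species that holds the substrate changes by six tenths of a point or more over the second half of the time

* at 15 d, what has stopped the reaction, if anything has (it is still moving / forward and back rates have come level / all of the substrate has reacted)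
* part of the substrate gone at 15 d
* the triple product standing at 15 d, as a percentage of the substrate charged

1. The substrate gives a first way. With the gas held, I treat its fall as pseudo-first-order: from the whole charge to 11% in 0.833 d reads as a half-life of 0.262 d.

2. The triple product gives a second way, from different readings. I take the gap, the triple product still missing from the charge. The half-life of that gap comes from its fall between 1.67 d and 2.50 d, from 15.0% to 2.00%, and reads 0.286 d.

3. The two nearly agree, and I trust that figure as a rough one, since the later gap stands close to the scatter of 1.5 percentage points. I carry the second because it is slower.

4. From 2.50 d to 15 d fit 43.8 half-lives. A gap of 2.00% halved that many times cannot be read, so I expect the substrate gone and the charge standing as triple product. A slow drain after 3.00 d lies outside these readings.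

5. The forecast says all of the substrate has reacted, with 100% gone and 99.5% triple product (range 96% to 100%): “essentially all substrate converted to triple product”.

6. In this flask, all of the substrate has reacted, with 100% gone and 100% triple product.

    partner + single product → bis adduct + released group (k = 0.680 /M/h)
    gas ⇌ partner, rate k2*(csat - [partner]) (kL = 1.60 /h)
    substrate + partner → single product + released group (k = 1.10 /M/h)
    partner + bis adduct → triple product + released group (k = 1.30 /M/h)

In this flask the gap was 22.5% at 1.50 d. From there to 7.50 d my half-life counts 21.0 halvings, and the triple product then stands at 100%. The neighbouring flask is charged with 0.42 M of substrate, a quarter of this charge. Lending it the same half-life gives the same 43.8 halvings after 2.50 d. That neighbouring flask holds 0% of its substrate unbound at 15.0 d, and its triple product stands at 100%.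

The data were computed for substances that don't exist; noise was put on by code.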